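## Retrosynthetic overview

1. Target 29 ⇐ methyl ester 27. The side chain C15(Me)=C16–prenyl ⇐ terminal alkyne 24 (Negishi methylalumination, Pd-catalysed prenylation); the alkyne carbon C15 ⇐ the N-acyl carbon of an Evans imide.
2. Key disconnection, and the only ring (14-membered, closed in step 10): C12–C13 by a macrocyclising B-alkyl Suzuki–Miyaura coupling onto a preformed (E)-vinyl iodide. The obvious closures (macro-olefination at the C7=C8 enoate, RCM, sulfone or cyanohydrin alkylation) are avoided.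
3. C1–C2 and the stereocentre ⇐ deconjugative Evans alkylation of a crotonyl imide with a neryl-type bromide. The crotonyl unit is a four-carbon chiral linchpin: its acyl carbon becomes C15, its vinyl group becomes C14–C13.
4. Linear C2–C12 chain ⇐ Wittig reaction of the neryl acetate-derived aldehyde (C2–C7, Z-alkene from the pool) with an α-substituted ylide built from (2E)-2,5-diiodopent-2-ene (C9–C12) and Ph3P=CHCO2Me (C8 and the carboxyl).

Assumption: ring atoms are numbered C1 (stereocentre) to C14 in the order of the target SMILES and the side chain C15–C19; reagents named only in Conditions lines are taken as purchasable.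

## Route

Step 1
Reactants: 1 neryl acetate
Product: 2 (2Z)-5-(3,3-dimethyloxiran-2-yl)-3-methylpent-2-en-1-yl acetate
Conditions: mCPBA (1.0 equiv), CH2Cl2, 0 °C
Reagents that add atoms: meta-chloroperoxybenzoic acid, OOC(=O)c1cccc(Cl)c1
Why: Prilezhaev epoxidation takes the electron-rich distal alkene because the 2,3-alkene is deactivated by the allylic acetate; the epoxide stereocentre is racemic and is destroyed in step 2.

Step 2
Reactants: 2 (2Z)-5-(3,3-dimethyloxiran-2-yl)-3-methylpent-2-en-1-yl acetate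
Product: 4 (2Z)-3-methyl-6-oxohex-2-en-1-yl acetate, via vicinal diol 3 (not isolated)
Conditions: H5IO6 (1.2 equiv), THF/H2O, 0 °C
Reagents that add atoms: none
Why: Acid-mediated epoxide hydrolysis followed by Malaprade glycol cleavage removes the terminal carbons as acetone and leaves the Z-alkene and the allylic acetate untouched.

Step 3
Reactants: 5 pent-3-yn-1-ol
Product: 7 (3E)-4-iodopent-3-en-1-ol, via alkenylzirconocene chloride 6 (not isolated)
Conditions: Cp2Zr(H)Cl (2.6 equiv), THF, 23 → 45 °C; then I2, 0 °C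
Reagents that add atoms: iodine, [I][I]
Why: Schwartz hydrozirconation adds H–Zr syn and, after equilibration with excess hydride, places zirconium on the less hindered methyl-bearing carbon; iododezirconation with retention gives the (E)-2-iodo-2-alkene.

Step 4
Reactants: 7 (3E)-4-iodopent-3-en-1-ol
Product: 8 (2E)-2,5-diiodopent-2-ene
Conditions: I2, PPh3, imidazole, CH2Cl2, 0 °C
Reagents that add atoms: iodine, [I][I]
Why: Appel iodination converts the primary alcohol to the iodide by SN2 displacement and does not touch the vinyl iodide.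

Step 5
Reactants: 8 (2E)-2,5-diiodopent-2-ene; 9 methyl (triphenyl-λ5-phosphanylidene)acetate
Product: 11 methyl (5E)-6-iodo-2-(triphenyl-λ5-phosphanylidene)hept-5-enoate, via phosphonium iodide 10 (not isolated)
Conditions: 9 (2.1 equiv), EtOAc, 75 °C, 36 h; filter off the precipitated phosphonium salt
Reagents that add atoms: none
Why: Bestmann C-alkylation of the stabilised ylide occurs only at the sp3 iodide, and the second equivalent of ylide deprotonates the new phosphonium salt (transylidation), driven by precipitation of the simple phosphonium iodide.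

Step 6
Reactants: 4 (2Z)-3-methyl-6-oxohex-2-en-1-yl acetate; 11 methyl (5E)-6-iodo-2-(triphenyl-λ5-phosphanylidene)hept-5-enoate
Product: 13 methyl (2E,6Z)-8-hydroxy-2-[(3E)-4-iodopent-3-en-1-yl]-6-methylocta-2,6-dienoate, via allylic acetate 12 (not isolated)
Conditions: CH2Cl2, 23 → 40 °C, 24 h; then MeOH, K2CO3 (0.2 equiv), 0 → 23 °C
Reagents that add atoms: none
Why: Wittig olefination with an α-substituted ester-stabilised ylide gives the trisubstituted (E)-enoate (C6 cis to C9, ester trans to C6) with high selectivity, and catalytic K2CO3 in methanol then removes the acetate by transesterification while the methyl ester stays methyl.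

Step 7
Reactants: 13 methyl (2E,6Z)-8-hydroxy-2-[(3E)-4-iodopent-3-en-1-yl]-6-methylocta-2,6-dienoate
Product: 14 methyl (2E,6Z)-8-bromo-2-[(3E)-4-iodopent-3-en-1-yl]-6-methylocta-2,6-dienoate
Conditions: CBr4, PPh3, CH2Cl2, −20 → 0 °C
Reagents that add atoms: tetrabromomethane, BrC(Br)(Br)Br
Why: Appel bromination of the primary allylic alcohol is an SN2 process that keeps the Z geometry, as in the standard preparation of neryl bromide.

Step 8
Reactants: 15 (4S)-4-benzyl-1,3-oxazolidin-2-one; 16 (2E)-but-2-enoic anhydride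
Product: 17 (4S)-4-benzyl-3-[(2E)-but-2-enoyl]-1,3-oxazolidin-2-one
Conditions: Et3N, LiCl, THF, −20 → 23 °C
Reagents that add atoms: none
Why: Lithium chloride/triethylamine-promoted N-acylation of the oxazolidinone with the anhydride is mild and avoids the polymerisation seen with enoyl chlorides and strong base.

Step 9
Reactants: 17 (4S)-4-benzyl-3-[(2E)-but-2-enoyl]-1,3-oxazolidin-2-one; 14 methyl (2E,6Z)-8-bromo-2-[(3E)-4-iodopent-3-en-1-yl]-6-methylocta-2,6-dienoate
Product: 19 methyl (2E,6Z,9S)-9-{[(4S)-4-benzyl-2-oxo-1,3-oxazolidin-3-yl]carbonyl}-2-[(3E)-4-iodopent-3-en-1-yl]-6-methylundeca-2,6,10-trienoate, via sodium dienolate 18 (not isolated)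
Conditions: 17 (1.4 equiv) added to NaN(SiMe3)2 (1.35 equiv), THF, −78 °C, 1 h; then 14, −78 → −40 °C; pH 7 buffer quench
Reagents that add atoms: none
Why: Deconjugative Evans asymmetric alkylation: γ-deprotonation of the s-cis crotonyl imide gives the chelated (Z)-dienolate, which is alkylated at the α-carbon by the allylic bromide on the face opposite the benzyl group, setting C1 (descriptor S here, R in the target after the priority change) and leaving the vinyl group that becomes C14–C13.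

Step 10
Reactants: 19 methyl (2E,6Z,9S)-9-{[(4S)-4-benzyl-2-oxo-1,3-oxazolidin-3-yl]carbonyl}-2-[(3E)-4-iodopent-3-en-1-yl]-6-methylundeca-2,6,10-trienoate
Product: 21 methyl (1E,5Z,8R,11E)-8-{[(4S)-4-benzyl-2-oxo-1,3-oxazolidin-3-yl]carbonyl}-5,11-dimethylcyclotetradeca-1,5,11-triene-1-carboxylate, via B-alkyl-9-BBN borane 20 (not isolated)
Conditions: 9-BBN (1.5 equiv), THF, 0 → 23 °C; then syringe-pump addition (12 h) to Pd(dppf)Cl2 (20 mol %), AsPh3 (20 mol %), K3PO4 (3 equiv), DMF/THF/H2O, 45 °C, final 1 mM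
Reagents that add atoms: none
Why: 9-BBN hydroborates only the monosubstituted vinyl group (anti-Markovnikov), and the primary borane then undergoes intramolecular B-alkyl Suzuki–Miyaura coupling with the vinyl iodide with retention of its (E) geometry, closing the 14-membered ring at C12–C13 under high dilution without touching C1.

Step 11
Reactants: 21 methyl (1E,5Z,8R,11E)-8-{[(4S)-4-benzyl-2-oxo-1,3-oxazolidin-3-yl]carbonyl}-5,11-dimethylcyclotetradeca-1,5,11-triene-1-carboxylate
Product: 22 methyl (1E,5Z,8R,11E)-8-(hydroxymethyl)-5,11-dimethylcyclotetradeca-1,5,11-triene-1-carboxylate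
Conditions: NaBH4 (4 equiv), THF/H2O (4:1), 0 → 23 °C
Reagents that add atoms: none
Why: Reductive removal of the Evans auxiliary: borohydride attacks the activated imide acyl carbon far faster than the hindered conjugated methyl ester, giving the primary alcohol without epimerisation.

Step 12
Reactants: 22 methyl (1E,5Z,8R,11E)-8-(hydroxymethyl)-5,11-dimethylcyclotetradeca-1,5,11-triene-1-carboxylate
Product: 23 methyl (1E,5Z,8R,11E)-8-formyl-5,11-dimethylcyclotetradeca-1,5,11-triene-1-carboxylate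
Conditions: Dess–Martin periodinane (1.3 equiv), CH2Cl2, 0 → 23 °C
Reagents that add atoms: none
Why: Dess–Martin oxidation gives the α-branched aldehyde under near-neutral conditions, so C1 does not epimerise and the alkenes are untouched.

Step 13
Reactants: 23 methyl (1E,5Z,8R,11E)-8-formyl-5,11-dimethylcyclotetradeca-1,5,11-triene-1-carboxylate
Product: 24 methyl (1E,5Z,8R,11E)-8-ethynyl-5,11-dimethylcyclotetradeca-1,5,11-triene-1-carboxylate
Conditions: dimethyl (1-diazo-2-oxopropyl)phosphonate (1.5 equiv), K2CO3 (2 equiv), MeOH, 0 → 23 °C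
Reagents that add atoms: dimethyl (1-diazo-2-oxopropyl)phosphonate, COP(=O)(OC)C(=[N+]=[N-])C(C)=O
Why: Ohira–Bestmann (Seyferth–Gilbert) homologation converts the aldehyde into the terminal alkyne through an alkylidene carbene 1,2-shift under mild carbonate conditions that normally preserve an α-stereocentre.

Step 14
Reactants: 24 methyl (1E,5Z,8R,11E)-8-ethynyl-5,11-dimethylcyclotetradeca-1,5,11-triene-1-carboxylate; 25 1-chloro-3-methylbut-2-ene
Product: 27 methyl (1E,5Z,8R,11E)-5,11-dimethyl-8-[(2E)-6-methylhepta-2,5-dien-2-yl]cyclotetradeca-1,5,11-triene-1-carboxylate, via alkenylalane 26 (not isolated)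
Conditions: Me3Al (2.5 equiv), Cp2ZrCl2 (0.3 equiv), CH2Cl2, 0 → 23 °C; then 25, Pd(PPh3)4 (5 mol %), THF, 23 °C
Reagents that add atoms: trimethylaluminium, C[Al](C)C
Why: Negishi zirconium-catalysed methylalumination adds Me–Al syn across the terminal alkyne (methyl to the internal carbon), and palladium-catalysed allylation of the alkenylalane at the primary carbon of prenyl chloride proceeds with retention, giving the (E)-trisubstituted alkene of the skipped-diene side chain.

Step 15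
Reactants: 27 methyl (1E,5Z,8R,11E)-5,11-dimethyl-8-[(2E)-6-methylhepta-2,5-dien-2-yl]cyclotetradeca-1,5,11-triene-1-carboxylate
Product: 29 (1E,5Z,8R,11E)-5,11-dimethyl-8-[(2E)-6-methylhepta-2,5-dien-2-yl]cyclotetradeca-1,5,11-triene-1-carboxylic acid, via lithium carboxylate 28 (not isolated)
Conditions: LiOH·H2O (10 equiv), THF/MeOH/H2O, 50 °C; then 1 M HCl to pH 3, 0 °C
Reagents that add atoms: lithium hydroxide, [Li+].[OH-]
Why: Saponification by acyl–oxygen cleavage leaves the non-acidic allylic stereocentre and all alkene geometries unchanged, and brief cold acidification frees the acid.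

## Compound list

1 | neryl acetate = (2Z)-3,7-dimethylocta-2,6-dien-1-yl acetate | CC(C)=CCC/C(C)=C\COC(C)=O | starting material
2 | (2Z)-5-(3,3-dimethyloxiran-2-yl)-3-methylpent-2-en-1-yl acetate (racemic at the oxirane carbon) | CC1(C)OC1CC/C(C)=C\COC(C)=O | intermediate
3 | (2Z)-6,7-dihydroxy-3,7-dimethyloct-2-en-1-yl acetate (racemic; not isolated) | CC(C)(O)C(O)CC/C(C)=C\COC(C)=O | intermediate
4 | (2Z)-3-methyl-6-oxohex-2-en-1-yl acetate | O=CCC/C(C)=C\COC(C)=O | intermediate
5 | pent-3-yn-1-ol | CC#CCCO | starting material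
6 | (3E)-pent-3-en-1-ol carrying Cp2Zr(Cl) on oxygen and on C4, zirconium cis to the C3 hydrogen (not isolated) | C/C(=C\CCO[Zr](Cl)(C1C=CC=C1)C1C=CC=C1)[Zr](Cl)(C1C=CC=C1)C1C=CC=C1 | intermediate
7 | (3E)-4-iodopent-3-en-1-ol | C/C(I)=C\CCO | intermediate
8 | (2E)-2,5-diiodopent-2-ene | C/C(I)=C\CCI | intermediate
9 | methyl (triphenyl-λ5-phosphanylidene)acetate | COC(=O)C=P(c1ccccc1)(c1ccccc1)c1ccccc1 | starting material
10 | [(5E)-6-iodo-1-methoxy-1-oxohept-5-en-2-yl]triphenylphosphonium iodide (racemic; not isolated) | COC(=O)C(CC/C=C(\C)I)[P+](c1ccccc1)(c1ccccc1)c1ccccc1.[I-] | intermediate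
11 | methyl (5E)-6-iodo-2-(triphenyl-λ5-phosphanylidene)hept-5-enoate | COC(=O)C(CC/C=C(\C)I)=P(c1ccccc1)(c1ccccc1)c1ccccc1 | intermediate
12 | methyl (2E,6Z)-8-acetoxy-2-[(3E)-4-iodopent-3-en-1-yl]-6-methylocta-2,6-dienoate (not isolated) | COC(=O)/C(=C/CC/C(C)=C\COC(C)=O)CC/C=C(\C)I | intermediate
13 | methyl (2E,6Z)-8-hydroxy-2-[(3E)-4-iodopent-3-en-1-yl]-6-methylocta-2,6-dienoate | COC(=O)/C(=C/CC/C(C)=C\CO)CC/C=C(\C)I | intermediate
14 | methyl (2E,6Z)-8-bromo-2-[(3E)-4-iodopent-3-en-1-yl]-6-methylocta-2,6-dienoate | COC(=O)/C(=C/CC/C(C)=C\CBr)CC/C=C(\C)I | intermediate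
15 | (4S)-4-benzyl-1,3-oxazolidin-2-one | O=C1OC[C@H](Cc2ccccc2)N1 | starting material
16 | (2E)-but-2-enoic anhydride (crotonic anhydride) | C/C=C/C(=O)OC(=O)/C=C/C | starting material
17 | (4S)-4-benzyl-3-[(2E)-but-2-enoyl]-1,3-oxazolidin-2-one | C/C=C/C(=O)N1[C@@H](Cc2ccccc2)COC1=O | intermediate
18 | sodium (1Z)-1-[(4S)-4-benzyl-2-oxo-1,3-oxazolidin-3-yl]buta-1,3-dien-1-olate (not isolated) | [Na+].[O-]/C(=C\C=C)N1[C@@H](Cc2ccccc2)COC1=O | intermediate
19 | methyl (2E,6Z,9S)-9-{[(4S)-4-benzyl-2-oxo-1,3-oxazolidin-3-yl]carbonyl}-2-[(3E)-4-iodopent-3-en-1-yl]-6-methylundeca-2,6,10-trienoate | C=C[C@H](C/C=C(/C)CC/C=C(/C(=O)OC)CC/C=C(\C)I)C(=O)N1[C@@H](Cc2ccccc2)COC1=O | intermediate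
20 | methyl (2E,6Z,9R)-9-{[(4S)-4-benzyl-2-oxo-1,3-oxazolidin-3-yl]carbonyl}-11-(9-borabicyclo[3.3.1]nonan-9-yl)-2-[(3E)-4-iodopent-3-en-1-yl]-6-methylundeca-2,6-dienoate (not isolated) | B1(C2CCCC1CCC2)CC[C@H](C/C=C(/C)CC/C=C(/C(=O)OC)CC/C=C(\C)I)C(=O)N1[C@@H](Cc2ccccc2)COC1=O | intermediate
21 | methyl (1E,5Z,8R,11E)-8-{[(4S)-4-benzyl-2-oxo-1,3-oxazolidin-3-yl]carbonyl}-5,11-dimethylcyclotetradeca-1,5,11-triene-1-carboxylate | O=C(N2[C@@H](Cc3ccccc3)COC2=O)[C@H]1C/C=C(/C)CC/C=C(/C(=O)OC)CC/C=C(\C)CC1 | intermediate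
22 | methyl (1E,5Z,8R,11E)-8-(hydroxymethyl)-5,11-dimethylcyclotetradeca-1,5,11-triene-1-carboxylate | OC[C@H]1C/C=C(/C)CC/C=C(/C(=O)OC)CC/C=C(\C)CC1 | intermediate
23 | methyl (1E,5Z,8R,11E)-8-formyl-5,11-dimethylcyclotetradeca-1,5,11-triene-1-carboxylate | O=C[C@H]1C/C=C(/C)CC/C=C(/C(=O)OC)CC/C=C(\C)CC1 | intermediate
24 | methyl (1E,5Z,8R,11E)-8-ethynyl-5,11-dimethylcyclotetradeca-1,5,11-triene-1-carboxylate | C#C[C@H]1C/C=C(/C)CC/C=C(/C(=O)OC)CC/C=C(\C)CC1 | intermediate
25 | 1-chloro-3-methylbut-2-ene (prenyl chloride) | CC(C)=CCCl | starting material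
26 | methyl (1E,5Z,8R,11E)-8-[(1E)-1-(dimethylalumanyl)prop-1-en-2-yl]-5,11-dimethylcyclotetradeca-1,5,11-triene-1-carboxylate (not isolated) | C[Al](C)/C=C(\C)[C@H]1C/C=C(/C)CC/C=C(/C(=O)OC)CC/C=C(\C)CC1 | intermediate
27 | methyl (1E,5Z,8R,11E)-5,11-dimethyl-8-[(2E)-6-methylhepta-2,5-dien-2-yl]cyclotetradeca-1,5,11-triene-1-carboxylate | CC(C)=CC/C=C(\C)[C@H]1C/C=C(/C)CC/C=C(/C(=O)OC)CC/C=C(\C)CC1 | intermediate
28 | lithium (1E,5Z,8R,11E)-5,11-dimethyl-8-[(2E)-6-methylhepta-2,5-dien-2-yl]cyclotetradeca-1,5,11-triene-1-carboxylate (not isolated) | [Li+].CC(C)=CC/C=C(\C)[C@H]1C/C=C(/C)CC/C=C(/C([O-])=O)CC/C=C(\C)CC1 | intermediate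
29 | (1E,5Z,8R,11E)-5,11-dimethyl-8-[(2E)-6-methylhepta-2,5-dien-2-yl]cyclotetradeca-1,5,11-triene-1-carboxylic acid (CNP0112585.1) | CC(C)=CC/C=C(\C)[C@H]1C/C=C(/C)CC/C=C(/C(=O)O)CC/C=C(\C)CC1 | target

## Step count and risk

Total step count: 15.
Longest linear sequence: 12 steps (steps 3, 4, 5, 6, 7, 9, 10, 11, 12, 13, 14, 15, from pent-3-yn-1-ol).

Three steps most likely to fail:

**Step 9 (deconjugative alkylation).** The dienolate may self-condense with unreacted crotonyl imide, react partly at the γ-carbon, or give a product that slips into conjugation. The fallback sets out from 15 and 14 and comes back at 19, replacing the dienolate by an ordinary saturated enolate with a latent vinyl group. Acylation of 15 with 4-(phenylselanyl)butanoic acid (pivaloyl chloride, Et3N, LiCl) gives (4S)-4-benzyl-3-[4-(phenylselanyl)butanoyl]-1,3-oxazolidin-2-one F1. NaN(SiMe3)2 at −78 °C forms sodium (1Z)-1-[(4S)-4-benzyl-2-oxo-1,3-oxazolidin-3-yl]-4-(phenylselanyl)but-1-en-1-olate F2, which is alkylated by 14 in the standard Evans manner to methyl (2E,6Z,9S)-9-{[(4S)-4-benzyl-2-oxo-1,3-oxazolidin-3-yl]carbonyl}-2-[(3E)-4-iodopent-3-en-1-yl]-6-methyl-11-(phenylselanyl)undeca-2,6-dienoate F3. H2O2/pyridine at 0 °C gives the selenoxide methyl (2E,6Z,9S)-9-{[(4S)-4-benzyl-2-oxo-1,3-oxazolidin-3-yl]carbonyl}-2-[(3E)-4-iodopent-3-en-1-yl]-6-methyl-11-(benzeneseleninyl)undeca-2,6-dienoate F4, whose syn-elimination at 23 °C unveils the terminal vinyl group and delivers 19.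

**Step 10 (macrocyclising B-alkyl Suzuki–Miyaura).** Oligomerisation, protodeboronation or imide hydrolysis in the basic aqueous medium may win over ring closure. The fallback sets out from 15 and 13 and comes back at 21, moving the ring closure to C1–C2 so that ring and stereocentre form together.
- Acylation of 15 with but-3-enoic acid (pivaloyl chloride, Et3N, LiCl) gives (4S)-4-benzyl-3-(but-3-enoyl)-1,3-oxazolidin-2-one F5.
- 9-BBN gives (4S)-4-benzyl-3-[4-(9-borabicyclo[3.3.1]nonan-9-yl)butanoyl]-1,3-oxazolidin-2-one F6, which is coupled intermolecularly (Pd(dppf)Cl2, AsPh3, K3PO4) with the vinyl iodide of 13. This gives methyl (2E,6Z)-2-[(3E)-8-[(4S)-4-benzyl-2-oxo-1,3-oxazolidin-3-yl]-4-methyl-8-oxooct-3-en-1-yl]-8-hydroxy-6-methylocta-2,6-dienoate F7.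
- CBr4/PPh3 gives methyl (2E,6Z)-2-[(3E)-8-[(4S)-4-benzyl-2-oxo-1,3-oxazolidin-3-yl]-4-methyl-8-oxooct-3-en-1-yl]-8-bromo-6-methylocta-2,6-dienoate F8.
- NaN(SiMe3)2 in THF at 2 mM, −78 → −40 °C, forms the sodium (Z)-imide enolate of this bromide F9, which closes the ring by attack on the allylic bromide from the face opposite the benzyl group and gives 21.
- This macrocyclising Evans alkylation has no direct precedent. Its nearest relatives are intermolecular Evans allylations and the carbanion–allylic halide ring closures used for cembranoids.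

**Step 14 (methylalumination and prenylation beside a methyl ester).** Me3Al may complex or attack the ester, and the carbometalation next to the branched centre may be slow. The fallback sets out from 24 and comes back at 27, using boron in place of aluminium. Copper-catalysed methylboration (CuCl, Xantphos, B2pin2, MeI, NaOtBu, THF, 23 °C; syn addition, boron on the terminal carbon) gives methyl (1E,5Z,8R,11E)-5,11-dimethyl-8-[(1E)-1-(4,4,5,5-tetramethyl-1,3,2-dioxaborolan-2-yl)prop-1-en-2-yl]cyclotetradeca-1,5,11-triene-1-carboxylate F10. Suzuki–Miyaura coupling with 1-bromo-3-methylbut-2-ene (Pd(PPh3)4, K3PO4, THF/H2O) then gives 27 with retention of the alkene geometry.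

## Further compounds

F1 | step 9 | (4S)-4-benzyl-3-[4-(phenylselanyl)butanoyl]-1,3-oxazolidin-2-one | O=C(CCC[Se]c1ccccc1)N1[C@@H](Cc2ccccc2)COC1=O
F2 | step 9 | sodium (1Z)-1-[(4S)-4-benzyl-2-oxo-1,3-oxazolidin-3-yl]-4-(phenylselanyl)but-1-en-1-olate | [Na+].[O-]/C(=C\CC[Se]c1ccccc1)N1[C@@H](Cc2ccccc2)COC1=O
F3 | step 9 | methyl (2E,6Z,9S)-9-{[(4S)-4-benzyl-2-oxo-1,3-oxazolidin-3-yl]carbonyl}-2-[(3E)-4-iodopent-3-en-1-yl]-6-methyl-11-(phenylselanyl)undeca-2,6-dienoate | c1ccccc1[Se]CC[C@H](C/C=C(/C)CC/C=C(/C(=O)OC)CC/C=C(\C)I)C(=O)N1[C@@H](Cc2ccccc2)COC1=O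
F4 | step 9 | methyl (2E,6Z,9S)-9-{[(4S)-4-benzyl-2-oxo-1,3-oxazolidin-3-yl]carbonyl}-2-[(3E)-4-iodopent-3-en-1-yl]-6-methyl-11-(benzeneseleninyl)undeca-2,6-dienoate (mixture at selenium) | O=[Se](c1ccccc1)CC[C@H](C/C=C(/C)CC/C=C(/C(=O)OC)CC/C=C(\C)I)C(=O)N1[C@@H](Cc2ccccc2)COC1=O
F5 | step 10 | (4S)-4-benzyl-3-(but-3-enoyl)-1,3-oxazolidin-2-one | C=CCC(=O)N1[C@@H](Cc2ccccc2)COC1=O
F6 | step 10 | (4S)-4-benzyl-3-[4-(9-borabicyclo[3.3.1]nonan-9-yl)butanoyl]-1,3-oxazolidin-2-one | B1(C2CCCC1CCC2)CCCC(=O)N1[C@@H](Cc2ccccc2)COC1=O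
F7 | step 10 | methyl (2E,6Z)-2-[(3E)-8-[(4S)-4-benzyl-2-oxo-1,3-oxazolidin-3-yl]-4-methyl-8-oxooct-3-en-1-yl]-8-hydroxy-6-methylocta-2,6-dienoate | COC(=O)/C(=C/CC/C(C)=C\CO)CC/C=C(\C)CCCC(=O)N1[C@@H](Cc2ccccc2)COC1=O
F8 | step 10 | methyl (2E,6Z)-2-[(3E)-8-[(4S)-4-benzyl-2-oxo-1,3-oxazolidin-3-yl]-4-methyl-8-oxooct-3-en-1-yl]-8-bromo-6-methylocta-2,6-dienoate | COC(=O)/C(=C/CC/C(C)=C\CBr)CC/C=C(\C)CCCC(=O)N1[C@@H](Cc2ccccc2)COC1=O
F9 | step 10 | sodium (Z)-imide enolate of F8 (O–Na on the imide acyl carbon, C=C to C1) | [Na+].COC(=O)/C(=C/CC/C(C)=C\CBr)CC/C=C(\C)CC/C=C(\[O-])N1[C@@H](Cc2ccccc2)COC1=O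
F10 | step 14 | methyl (1E,5Z,8R,11E)-5,11-dimethyl-8-[(1E)-1-(4,4,5,5-tetramethyl-1,3,2-dioxaborolan-2-yl)prop-1-en-2-yl]cyclotetradeca-1,5,11-triene-1-carboxylate | CC1(C)OB(/C=C(\C)[C@H]2C/C=C(/C)CC/C=C(/C(=O)OC)CC/C=C(\C)CC2)OC1(C)C
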